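**Plan**

- Feature: ring B is a benzoyl ring whose only other substituent is a hydroxyl on C3′, meta to the carbonyl-bearing C1′. A furan oxygen left meta to an acyl group is what a 2-acyl-7-oxabicyclo[2.2.1]heptadiene gives when its oxygen bridge opens.
- Retrosynthesis: cut the two aryl–prenyl bonds at C3 and C5 of ring A, put methyl groups back on O2 and O6, cut ring B at C1′–C6′ and C2′–C3′ to an aryl ethynyl ketone plus furan, then cut the carbonyl–alkyne bond to 2,4,6-trimethoxybenzaldehyde.
- Forward: ring A is bought; acetylide addition and oxidation give the ynone; ring B is made by [4+2] cycloaddition to furan and aromatising bridge opening; then pivalate on the new phenol, cleavage of the two ortho methyl ethers, double C-prenylation and pivalate removal.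
- Stereochemistry: none to set; the only stereocentres on the way (propargylic alcohol, oxanorbornadiene) are racemic and are destroyed.

Key step: step 3

Remark on the chemistry: the target SMILES has no stereocentre and both alkenes end in two identical methyl groups, so "single enantiomer" is taken to mean the one achiral compound drawn. Ring A is numbered with C1 on the carbonyl (2,6-OH, 3,5-prenyl, 4-OMe); ring B with C1′ on the carbonyl and OH on C3′.

**Step 1**
Reactants: 1 2,4,6-trimethoxybenzaldehyde; 2 ethynylmagnesium bromide
Product: 3 rac-1-(2,4,6-trimethoxyphenyl)prop-2-yn-1-ol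
Conditions: 2 (1.3 equiv, 0.5 M in THF), THF, 0 °C → rt; sat. aq. NH4Cl
Reagents that add atoms: none
Why: Grignard 1,2-addition of the acetylide to a non-enolisable aryl aldehyde should give the propargylic alcohol as a racemate whose stereocentre is removed in step 2; the acid-labile trimethoxybenzylic alcohol is quenched under buffered conditions and carried on crude.

**Step 2**
Reactants: 3 rac-1-(2,4,6-trimethoxyphenyl)prop-2-yn-1-ol
Product: 4 1-(2,4,6-trimethoxyphenyl)prop-2-yn-1-one
Conditions: activated MnO2 (10 equiv), CH2Cl2, rt
Reagents that add atoms: none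
Why: MnO2 oxidation of a benzylic–propargylic alcohol runs under neutral, anhydrous conditions, so the ionisable benzylic position and the terminal ynone should both be tolerated.

**Step 3**
Reactants: 4 1-(2,4,6-trimethoxyphenyl)prop-2-yn-1-one; 5 furan
Product: 7 (3-hydroxyphenyl)(2,4,6-trimethoxyphenyl)methanone, via oxanorbornadiene ketone 6 (not isolated)
Conditions: 5 (10 equiv), EtAlCl2 (1.5 equiv), CH2Cl2, −40 °C → rt; aq. Rochelle salt
Reagents that add atoms: none
Why: EtAlCl2 on the ketone oxygen lowers the alkyne LUMO, so C2 and C5 of furan add across the terminal triple bond in a concerted, normal-demand [4+2] cycloaddition (the Lewis-acid-promoted furan/acetylenic carbonyl Diels–Alder reaction) to give 6, in which both new ring-B bonds (C1′–C6′ and C2′–C3′) are already made. On warming, aluminium on the bridging oxygen ionises the bridgehead C–O bond next to the acyl-bearing carbon, since that cyclohexadienyl cation keeps positive charge off the carbon attached to the carbonyl while the other ionisation would place it there, and loss of the proton from the remaining O-bearing bridgehead aromatises the ring, as in the known acid isomerisation of 7-oxanorbornadienes to phenols. The carbocycle thus closes by intermolecular cycloaddition (the oxygen-bridged ring formed with it is the one opened again), every atom of 4 and 5 is kept, and the furan oxygen ends as the hydroxyl meta to the ketone. The two bridgehead stereocentres of 6 form as a racemate and vanish on aromatisation, so no stereocontrol is involved. The step needs cycloaddition to outpace Friedel–Crafts-type conjugate addition of furan to the activated ynone and furan oligomerisation, which low temperature, excess furan and a proton-scavenging alkylaluminium Lewis acid are meant to secure, and it needs one direction of bridge opening, which the acyl group secures. Ring A carries only methyl ethers here, which EtAlCl2 should not cleave at or below room temperature, so neither chromone formation from a free ortho phenol nor any prenyl cyclisation can interfere.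

**Step 4**
Reactants: 7 (3-hydroxyphenyl)(2,4,6-trimethoxyphenyl)methanone
Product: 8 3-(2,4,6-trimethoxybenzoyl)phenyl pivalate
Conditions: PivCl (1.2 equiv), Et3N (1.5 equiv), DMAP (cat.), CH2Cl2, 0 °C → rt
Reagents that add atoms: pivaloyl chloride, CC(C)(C)C(=O)Cl
Why: DMAP-catalysed O-acylation of the single free phenol should be clean, and the pivalate is chosen because it resists BCl3 and amidine base and is later removed by base, not acid.

**Step 5**
Reactants: 8 3-(2,4,6-trimethoxybenzoyl)phenyl pivalate
Product: 10 3-(2,6-dihydroxy-4-methoxybenzoyl)phenyl pivalate, via mono-demethylated ketone 9 (not isolated)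
Conditions: BCl3 (4 equiv, 1 M in CH2Cl2), CH2Cl2, −78 °C → rt; H2O
Reagents that add atoms: none
Why: In this chelation-controlled ether cleavage, BCl3 bound to the ketone oxygen activates each flanking methoxy group through a six-membered chelate and chloride removes the methyl group, giving first 9 and then 10, while the 4-methoxy group (no chelate) and the hindered aryl pivalate should stay intact.

**Step 6**
Reactants: 10 3-(2,6-dihydroxy-4-methoxybenzoyl)phenyl pivalate; 11 prenyl bromide (1-bromo-3-methylbut-2-ene)
Product: 13 3-[2,6-dihydroxy-4-methoxy-3,5-bis(3-methylbut-2-en-1-yl)benzoyl]phenyl pivalate, via mono-prenyl phenol 12 (not isolated)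
Conditions: 11 (2.4 equiv), DBU (2.5 equiv), THF, 0 °C → rt
Reagents that add atoms: none
Why: This is the classical base-mediated C-prenylation of an acylphloroglucinol-type phenoxide, where C3 and C5 are the only free ring carbons and each is ortho to one and para to the other phenoxide oxygen, the hydrogen-bonded amidinium ion pair in THF favours attack through carbon, and the pivalate keeps the ring-B oxygen out of the alkylation.

**Step 7**
Reactants: 13 3-[2,6-dihydroxy-4-methoxy-3,5-bis(3-methylbut-2-en-1-yl)benzoyl]phenyl pivalate
Product: 14 (2,6-dihydroxy-4-methoxy-3,5-bis(3-methylbut-2-en-1-yl)phenyl)(3-hydroxyphenyl)methanone (CNP0425861.0)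
Conditions: NaOMe (5 equiv), degassed MeOH, 0 °C → rt, Ar; AcOH
Reagents that add atoms: none
Why: Methoxide-mediated transesterification of the aryl pivalate should free the ring-B phenol without acid, so the prenyl groups cannot cyclise onto the neighbouring hydroxyls, and exclusion of air protects the electron-rich phenoxide.

**Compound list**

1 | 2,4,6-trimethoxybenzaldehyde | COc1cc(OC)c(C=O)c(OC)c1 | starting material
2 | ethynylmagnesium bromide | C#C[Mg]Br | starting material
3 | rac-1-(2,4,6-trimethoxyphenyl)prop-2-yn-1-ol (racemate) | COc1cc(OC)c(C(O)C#C)c(OC)c1 | intermediate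
4 | 1-(2,4,6-trimethoxyphenyl)prop-2-yn-1-one | COc1cc(OC)c(C(=O)C#C)c(OC)c1 | intermediate
5 | furan | c1ccoc1 | starting material
6 | rac-(7-oxabicyclo[2.2.1]hepta-2,5-dien-2-yl)(2,4,6-trimethoxyphenyl)methanone (racemate, bridgehead hydrogens necessarily cis, one enantiomer drawn; not isolated) | COc1cc(OC)c(C(=O)C2=C[C@@H]3C=C[C@H]2O3)c(OC)c1 | intermediate
7 | (3-hydroxyphenyl)(2,4,6-trimethoxyphenyl)methanone | COc1cc(OC)c(C(=O)c2cccc(O)c2)c(OC)c1 | intermediate
8 | 3-(2,4,6-trimethoxybenzoyl)phenyl pivalate | COc1cc(OC)c(C(=O)c2cccc(OC(=O)C(C)(C)C)c2)c(OC)c1 | intermediate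
9 | 3-(2-hydroxy-4,6-dimethoxybenzoyl)phenyl pivalate (present in the flask as its O–BCl2 chelate; not isolated) | COc1cc(O)c(C(=O)c2cccc(OC(=O)C(C)(C)C)c2)c(OC)c1 | intermediate
10 | 3-(2,6-dihydroxy-4-methoxybenzoyl)phenyl pivalate | COc1cc(O)c(C(=O)c2cccc(OC(=O)C(C)(C)C)c2)c(O)c1 | intermediate
11 | prenyl bromide (1-bromo-3-methylbut-2-ene) | CC(C)=CCBr | starting material
12 | 3-[2,6-dihydroxy-4-methoxy-3-(3-methylbut-2-en-1-yl)benzoyl]phenyl pivalate (not isolated) | COc1cc(O)c(C(=O)c2cccc(OC(=O)C(C)(C)C)c2)c(O)c1CC=C(C)C | intermediate
13 | 3-[2,6-dihydroxy-4-methoxy-3,5-bis(3-methylbut-2-en-1-yl)benzoyl]phenyl pivalate | COc1c(CC=C(C)C)c(O)c(C(=O)c2cccc(OC(=O)C(C)(C)C)c2)c(O)c1CC=C(C)C | intermediate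
14 | (2,6-dihydroxy-4-methoxy-3,5-bis(3-methylbut-2-en-1-yl)phenyl)(3-hydroxyphenyl)methanone | COc1c(CC=C(C)C)c(O)c(C(=O)c2cccc(O)c2)c(O)c1CC=C(C)C | target

**Step count**

Total steps: 7. Longest linear sequence: 7 steps (1 → 14).

**Steps most likely to fail**

Step 3. The Lewis-acid-activated ynone may be intercepted by furan through conjugate, Friedel–Crafts-type addition, or furan may oligomerise, before cycloaddition and bridge opening are complete. Attack of an ortho methoxy oxygen on the activated alkyne is a second leak. The fallback takes ring B as a preformed arene instead of building it. It sets out from aldehyde 1, to which is added (3-((tert-butyldimethylsilyl)oxy)phenyl)magnesium bromide F1, prepared from commercial (3-bromophenoxy)(tert-butyl)dimethylsilane and magnesium in THF. This should give rac-(3-((tert-butyldimethylsilyl)oxy)phenyl)(2,4,6-trimethoxyphenyl)methanol F2. MnO2 oxidation in CH2Cl2 should then give (3-((tert-butyldimethylsilyl)oxy)phenyl)(2,4,6-trimethoxyphenyl)methanone F3, and TBAF in THF removes the silyl group to rejoin the route at 7.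

Step 6. The ambident phenoxide may alkylate on oxygen, the reaction may stall after the first prenyl group, or a second prenyl group may add to an already substituted carbon with loss of aromaticity. The fallback replaces direct C-alkylation by a sigmatropic route and sets out from 10. O-Allylation (allyl bromide, K2CO3, acetone, reflux) should give 3-(2,6-bis(allyloxy)-4-methoxybenzoyl)phenyl pivalate F4. A double aromatic Claisen rearrangement (N,N-diethylaniline, 190 °C) moves each allyl group to its only free ortho carbon, giving 3-(3,5-diallyl-2,6-dihydroxy-4-methoxybenzoyl)phenyl pivalate F5. Two-fold olefin cross-metathesis with 2-methyl-2-butene (Grubbs second-generation catalyst, CH2Cl2, 40 °C) converts both allyl groups into prenyl groups and rejoins the route at 13.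

Step 5. The second chelation-assisted cleavage may stall once the first aryloxyboron chelate has tied up the carbonyl oxygen, and forcing it may start to cleave the para methyl ether. The fallback, from 8, removes all three methyl groups and puts one back. BBr3 (CH2Cl2, −78 °C → rt) should give 3-(2,4,6-trihydroxybenzoyl)phenyl pivalate F6. Mono-O-methylation (Me2SO4 1.0 equiv, K2CO3, acetone, rt) should then occur at the 4-hydroxyl, the only one not hydrogen-bonded to the ketone and the most acidic, rejoining the route at 10.

**Further compounds**

F1 | step 3 | (3-((tert-butyldimethylsilyl)oxy)phenyl)magnesium bromide | CC(C)(C)[Si](C)(C)Oc1cccc([Mg]Br)c1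
F2 | step 3 | rac-(3-((tert-butyldimethylsilyl)oxy)phenyl)(2,4,6-trimethoxyphenyl)methanol | COc1cc(OC)c(C(O)c2cccc(O[Si](C)(C)C(C)(C)C)c2)c(OC)c1
F3 | step 3 | (3-((tert-butyldimethylsilyl)oxy)phenyl)(2,4,6-trimethoxyphenyl)methanone | COc1cc(OC)c(C(=O)c2cccc(O[Si](C)(C)C(C)(C)C)c2)c(OC)c1
F4 | step 6 | 3-(2,6-bis(allyloxy)-4-methoxybenzoyl)phenyl pivalate | COc1cc(OCC=C)c(C(=O)c2cccc(OC(=O)C(C)(C)C)c2)c(OCC=C)c1
F5 | step 6 | 3-(3,5-diallyl-2,6-dihydroxy-4-methoxybenzoyl)phenyl pivalate | COc1c(CC=C)c(O)c(C(=O)c2cccc(OC(=O)C(C)(C)C)c2)c(O)c1CC=C
F6 | step 5 | 3-(2,4,6-trihydroxybenzoyl)phenyl pivalate | Oc1cc(O)c(C(=O)c2cccc(OC(=O)C(C)(C)C)c2)c(O)c1
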